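Ring B is built last, from an open chain. The key step exploits its substitution: the oxygens at C2' and C4' flank the prenylated C3', and C1' carries ring C, which is the pattern of a 4-substituted 2-prenylcyclohexane-1,3-dione. A (3R)-chroman-3-ylacetate, with rings A and C and the C3 centre complete, is added as its silyl ketene acetal to 7-methylocta-1,6-dien-3-one (C1'–C6'), and the resulting keto ester closes by Claisen condensation (C2'–C3'). One flask thus gives the dione with the prenyl group already between the two oxygens. Regioselective enol methylation then marks the C4' oxygen; dehydrogenation, ester-to-aldehyde adjustment and deprotection complete the target.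

Key step: step 8

Remark: the sense of induction in step 3 is assigned from the usual steric model of diarylprolinol silyl ether enamines (attack on the face away from the diphenyl(silyloxy)methyl group), which leads from the (R)-catalyst to (3R); the (S)-catalyst would be used if the sense proved opposite. The dione of step 8 is drawn as the diketone although it should exist mainly as enols, and C1' and C3' of ring B carry no configuration wherever they are enolisable.

Step 1
Reactants: 1 methyl 2,4,6-trihydroxybenzoate
Product: 2 methyl 2,6-dihydroxy-4-methoxybenzoate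
Conditions: Me2SO4 (1.0 equiv), K2CO3 (1.05 equiv), acetone, rt
Reagents that add atoms: dimethyl sulfate, COS(=O)(=O)OC
Why: Williamson O-methylation should take the 4-OH, the most acidic hydroxyl and the only one not hydrogen-bonded to the ester, so that one equivalent of electrophile gives the symmetric monoether.

Step 2
Reactants: 2 methyl 2,6-dihydroxy-4-methoxybenzoate
Product: 3 methyl 2,6-dihydroxy-4-methoxy-3-[(4-methylphenyl)sulfonylmethyl]benzoate
Conditions: (CH2O)n (1.1 equiv), p-TolSO2Na (1.5 equiv), HCO2H/H2O, rt
Reagents that add atoms: formaldehyde (as paraformaldehyde), C=O; sodium 4-methylbenzenesulfinate, Cc1ccc(cc1)S(=O)[O-].[Na+]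
Why: In this Mannich-type three-component sulfonylmethylation the electron-rich ring is hydroxymethylated at C3 (equivalent to C5), the benzylic alcohol ionises in acid and sulfinate captures the cation at sulfur, and the electron-withdrawing sulfonylmethyl group should slow a second substitution.

Step 3
Reactants: 3 methyl 2,6-dihydroxy-4-methoxy-3-[(4-methylphenyl)sulfonylmethyl]benzoate; 4 methyl 4-oxobutanoate
Product: 6 methyl (3R)-2,7-dihydroxy-5-methoxy-3-(2-methoxy-2-oxoethyl)chroman-8-carboxylate (both C2 epimers), via ortho-quinone methide 5 (not isolated)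
Conditions: 4 (2 equiv), (R)-2-[diphenyl(trimethylsilyloxy)methyl]pyrrolidine (20 mol %), Na2CO3 (1.2 equiv), CH2Cl2/H2O, 0 °C → rt
Reagents that add atoms: none
Why: Base-induced loss of sulfinate gives the quinone methide, the catalyst-derived E-enamine of 4 attacks its exocyclic CH2 (enamine-catalysed formal [4+2], an α-benzylation of the aldehyde) and the phenol closes the lactol; C3 is set by attack on the enamine face away from the diphenyl(silyloxy)methyl group, and the closed lactol form should protect it from re-enolisation.

Step 4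
Reactants: 6 methyl (3R)-2,7-dihydroxy-5-methoxy-3-(2-methoxy-2-oxoethyl)chroman-8-carboxylate
Product: 7 methyl (3R)-7-hydroxy-5-methoxy-3-(2-methoxy-2-oxoethyl)chroman-8-carboxylate
Conditions: Et3SiH (3 equiv), BF3·OEt2 (2 equiv), CH2Cl2, −78 → −20 °C
Reagents that add atoms: none
Why: In this ionic hydrogenation of the lactol, BF3 ionises C2–OH to the cyclic oxocarbenium ion and excess silane at low temperature should deliver hydride faster than the ion can lose the C3 proton, so the C3 configuration is kept.

Step 5
Reactants: 7 methyl (3R)-7-hydroxy-5-methoxy-3-(2-methoxy-2-oxoethyl)chroman-8-carboxylate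
Product: 8 methyl (3R)-5-methoxy-3-(2-methoxy-2-oxoethyl)-7-(methoxymethoxy)chroman-8-carboxylate
Conditions: NaH (1.05 equiv), MOMCl, DMF, 0 °C
Reagents that add atoms: chloromethyl methyl ether, COCCl
Why: Williamson-type alkylation of the sodium phenoxide of the only free hydroxyl gives the methoxymethyl acetal, and the phenoxide is too weak a base to enolise either ester, so C3 is untouched.

Step 6
Reactants: 9 6-methylhept-5-en-2-one
Product: 10 1-(dimethylamino)-7-methyloct-6-en-3-one
Conditions: LiN(i-Pr)2, THF, −78 °C; (CH2=NMe2)I, −78 °C → rt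
Reagents that add atoms: N,N-dimethylmethyleneiminium iodide, C=[N+](C)C.[I-]
Why: This is a Mannich reaction of a preformed kinetic enolate: deprotonation at −78 °C takes the methyl group, so the iminium salt is attached at C1 and not at the more substituted α-carbon that an acid-mediated Mannich reaction would choose.

Step 7
Reactants: 10 1-(dimethylamino)-7-methyloct-6-en-3-one
Product: 12 7-methylocta-1,6-dien-3-one, via methiodide 11 (not isolated)
Conditions: MeI, Et2O, rt; then aq. NaHCO3, CH2Cl2, rt
Reagents that add atoms: none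
Why: Quaternisation followed by E1cB (Hofmann-type) elimination of trimethylamine from the β-ammonio ketone should give the vinyl ketone under mild conditions, and the enone is kept cold with a radical inhibitor and used at once.

Step 8
Reactants: 8 methyl (3R)-5-methoxy-3-(2-methoxy-2-oxoethyl)-7-(methoxymethoxy)chroman-8-carboxylate; 12 7-methylocta-1,6-dien-3-one
Product: 16 methyl (3R)-3-[2,4-dioxo-3-(3-methylbut-2-enyl)cyclohexyl]-5-methoxy-7-(methoxymethoxy)chroman-8-carboxylate, via silyl ketene acetal 13 (not isolated), via silyl enol ether adduct 14 (not isolated), via keto ester 15 (not isolated)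
Conditions: LiN(i-Pr)2, THF, −78 °C; TMSCl, −78 °C → rt; solvent to CH2Cl2, 12 (1.3 equiv), Yb(OTf)3 (10 mol %), −40 → 0 °C; solvent to THF, KOt-Bu (2.5 equiv), t-BuOH, 0 °C → rt; cold 1 M HCl to pH 3–4
Reagents that add atoms: none
Why: Enolisation of the acetate arm and O-silylation give ketene acetal 13, whose α-carbon (the future C1') adds to the Lewis-acid-activated vinyl ketone (Mukaiyama–Michael addition) to form C1'–C6' and leave silyl enol ether 14; tert-butoxide then desilylates it, the ketone enolates equilibrate through t-BuOH, and the enolate at C3' (the carbon carrying the prenyl chain) attacks the acetate carbonyl, expels methoxide and forms C2'–C3' (Claisen condensation of a δ-keto ester, Dieckmann type). The closest known reaction type is the Michael–Claisen synthesis of cyclohexane-1,3-diones from 5-oxoalkanoates. Ring B closes in the 6-(enolendo)-exo-trig mode. No stereocentre of the target is formed: C1' and C3' are enolisable and later become aromatic, while C3, β to the ester and never deprotonated, keeps its R configuration. The step needs 1,4- and single addition, which the neutral silyl ketene acetal under mild Lewis acid catalysis should secure where a lithium ester enolate would attack the carbonyl or start oligomerisation of the enone; it also needs closure from the right enolate onto the right ester, and here the C5' enolate could only form a four-membered ring while the C8 ester is shielded by two ortho oxygens and out of reach. Deprotonation of the product dione by alkoxide makes the sequence irreversible.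

Step 9
Reactants: 16 methyl (3R)-3-[2,4-dioxo-3-(3-methylbut-2-enyl)cyclohexyl]-5-methoxy-7-(methoxymethoxy)chroman-8-carboxylate
Product: 17 methyl (3R)-5-methoxy-3-[4-methoxy-3-(3-methylbut-2-enyl)-2-oxocyclohex-3-en-1-yl]-7-(methoxymethoxy)chroman-8-carboxylate
Conditions: Me2SO4 (1.1 equiv), K2CO3, acetone, rt → 50 °C
Reagents that add atoms: dimethyl sulfate, COS(=O)(=O)OC
Why: O-alkylation of the dione enolate with a hard electrophile (enol ether formation, C-methylation at the already substituted C3' being disfavoured) should go to the C4' oxygen, which has a CH2 neighbour, and not to the C2' oxygen beside the chromanyl-bearing C1', and any regioisomer is removed by chromatography.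

Step 10
Reactants: 17 methyl (3R)-5-methoxy-3-[4-methoxy-3-(3-methylbut-2-enyl)-2-oxocyclohex-3-en-1-yl]-7-(methoxymethoxy)chroman-8-carboxylate
Product: 21 methyl (3R)-3-[2-hydroxy-4-methoxy-3-(3-methylbut-2-enyl)phenyl]-5-methoxy-7-(methoxymethoxy)chroman-8-carboxylate, via selenide 18 (not isolated), via selenoxide 19 (not isolated), via dienone tautomer 20 (not isolated)
Conditions: LiN(i-Pr)2, THF, −78 °C; PhSeBr, −78 °C; then pyridine, 30% H2O2, 0 °C → rt
Reagents that add atoms: none
Why: Kinetic α'-deprotonation of the vinylogous ester at C1', α-selenenylation and selenoxide syn-elimination into the ring toward C6'–H (selenoxide dehydrogenation) give the cross-conjugated dienone, which is the keto tautomer of the phenol and should enolise at once; endocyclic elimination is the usual course for α-seleno cyclohexanones and leaves C3–H in place.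

Step 11
Reactants: 21 methyl (3R)-3-[2-hydroxy-4-methoxy-3-(3-methylbut-2-enyl)phenyl]-5-methoxy-7-(methoxymethoxy)chroman-8-carboxylate
Product: 22 [(3R)-3-[2-hydroxy-4-methoxy-3-(3-methylbut-2-enyl)phenyl]-5-methoxy-7-(methoxymethoxy)chroman-8-yl]methanol
Conditions: LiAlH4, THF, 0 °C → rt
Reagents that add atoms: none
Why: Hydride reduction of the hindered aryl ester gives the benzylic alcohol, the phenol being merely deprotonated and the prenyl alkene, the aryl ethers and the acetal being inert to LiAlH4.

Step 12
Reactants: 22 [(3R)-3-[2-hydroxy-4-methoxy-3-(3-methylbut-2-enyl)phenyl]-5-methoxy-7-(methoxymethoxy)chroman-8-yl]methanol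
Product: 23 (3R)-3-[2-hydroxy-4-methoxy-3-(3-methylbut-2-enyl)phenyl]-5-methoxy-7-(methoxymethoxy)chroman-8-carbaldehyde
Conditions: MnO2 (activated, excess), CH2Cl2, rt
Reagents that add atoms: none
Why: Heterogeneous benzylic oxidation with MnO2 should convert the electron-rich benzyl alcohol into the aldehyde under neutral conditions that spare the acid-labile trialkoxybenzyl alcohol, the phenol and the prenyl group.

Step 13
Reactants: 23 (3R)-3-[2-hydroxy-4-methoxy-3-(3-methylbut-2-enyl)phenyl]-5-methoxy-7-(methoxymethoxy)chroman-8-carbaldehyde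
Product: 24 (3R)-7-hydroxy-3-[2-hydroxy-4-methoxy-3-(3-methylbut-2-enyl)phenyl]-5-methoxychroman-8-carbaldehyde
Conditions: 2 M HCl (aq), THF, 0 °C → rt
Reagents that add atoms: none
Why: Acid hydrolysis of the aryl methoxymethyl acetal, activated by the ortho formyl group, should proceed under conditions too mild to cyclise the 2'-OH onto the prenyl alkene.

Compound list
1 | methyl 2,4,6-trihydroxybenzoate | COC(=O)c1c(O)cc(O)cc1O | starting material
2 | methyl 2,6-dihydroxy-4-methoxybenzoate | COC(=O)c1c(O)cc(OC)cc1O | intermediate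
3 | methyl 2,6-dihydroxy-4-methoxy-3-[(4-methylphenyl)sulfonylmethyl]benzoate | COC(=O)c1c(O)cc(OC)c(CS(=O)(=O)c2ccc(C)cc2)c1O | intermediate
4 | methyl 4-oxobutanoate | COC(=O)CCC=O | starting material
5 | methyl 2-hydroxy-4-methoxy-5-methylidene-6-oxocyclohexa-1,3-diene-1-carboxylate (ring-A ortho-quinone methide) | COC(=O)C1=C(O)C=C(OC)C(=C)C1=O | intermediate
6 | methyl (3R)-2,7-dihydroxy-5-methoxy-3-(2-methoxy-2-oxoethyl)chroman-8-carboxylate, both C2 epimers | COC(=O)C[C@@H]1C(O)Oc2c(C(=O)OC)c(O)cc(OC)c2C1 | intermediate
7 | methyl (3R)-7-hydroxy-5-methoxy-3-(2-methoxy-2-oxoethyl)chroman-8-carboxylate | COC(=O)C[C@@H]1COc2c(C(=O)OC)c(O)cc(OC)c2C1 | intermediate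
8 | methyl (3R)-5-methoxy-3-(2-methoxy-2-oxoethyl)-7-(methoxymethoxy)chroman-8-carboxylate | COC(=O)C[C@@H]1COc2c(C(=O)OC)c(OCOC)cc(OC)c2C1 | intermediate
9 | 6-methylhept-5-en-2-one | CC(=O)CCC=C(C)C | starting material
10 | 1-(dimethylamino)-7-methyloct-6-en-3-one | CN(C)CCC(=O)CCC=C(C)C | intermediate
11 | trimethyl(7-methyl-3-oxooct-6-enyl)ammonium iodide | C[N+](C)(C)CCC(=O)CCC=C(C)C.[I-] | intermediate
12 | 7-methylocta-1,6-dien-3-one | C=CC(=O)CCC=C(C)C | intermediate
13 | methyl (3R)-5-methoxy-3-[2-methoxy-2-(trimethylsilyloxy)ethenyl]-7-(methoxymethoxy)chroman-8-carboxylate, E/Z mixture | COC(O[Si](C)(C)C)=C[C@@H]1COc2c(C(=O)OC)c(OCOC)cc(OC)c2C1 | intermediate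
14 | methyl (3R)-5-methoxy-3-[1-methoxy-9-methyl-1-oxo-5-(trimethylsilyloxy)deca-4,8-dien-2-yl]-7-(methoxymethoxy)chroman-8-carboxylate, side-chain C2 unassigned | COC(=O)C(CC=C(O[Si](C)(C)C)CCC=C(C)C)[C@@H]1COc2c(C(=O)OC)c(OCOC)cc(OC)c2C1 | intermediate
15 | methyl (3R)-5-methoxy-3-(1-methoxy-9-methyl-1,5-dioxodec-8-en-2-yl)-7-(methoxymethoxy)chroman-8-carboxylate, side-chain C2 unassigned | COC(=O)C(CCC(=O)CCC=C(C)C)[C@@H]1COc2c(C(=O)OC)c(OCOC)cc(OC)c2C1 | intermediate
16 | methyl (3R)-3-[2,4-dioxo-3-(3-methylbut-2-enyl)cyclohexyl]-5-methoxy-7-(methoxymethoxy)chroman-8-carboxylate, C1' and C3' unassigned | CC(C)=CCC1C(=O)CCC(C1=O)[C@@H]1COc2c(C(=O)OC)c(OCOC)cc(OC)c2C1 | intermediate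
17 | methyl (3R)-5-methoxy-3-[4-methoxy-3-(3-methylbut-2-enyl)-2-oxocyclohex-3-en-1-yl]-7-(methoxymethoxy)chroman-8-carboxylate, C1' unassigned | COC1=C(CC=C(C)C)C(=O)C(CC1)[C@@H]1COc2c(C(=O)OC)c(OCOC)cc(OC)c2C1 | intermediate
18 | methyl 5-methoxy-3-[4-methoxy-3-(3-methylbut-2-enyl)-2-oxo-1-(phenylselanyl)cyclohex-3-en-1-yl]-7-(methoxymethoxy)chroman-8-carboxylate, C3 geometry as in 17 (descriptor 3S only because selenium raises the rank of C1'), C1' unassigned | COC1=C(CC=C(C)C)C(=O)C(CC1)([Se]c3ccccc3)[C@@H]4COc2c(C(=O)OC)c(OCOC)cc(OC)c2C4 | intermediate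
19 | selenoxide of 18: methyl 5-methoxy-3-[4-methoxy-3-(3-methylbut-2-enyl)-2-oxo-1-(phenylseleninyl)cyclohex-3-en-1-yl]-7-(methoxymethoxy)chroman-8-carboxylate, C3 geometry as in 17 (descriptor 3S) | COC1=C(CC=C(C)C)C(=O)C(CC1)([Se](=O)c3ccccc3)[C@@H]4COc2c(C(=O)OC)c(OCOC)cc(OC)c2C4 | intermediate
20 | methyl (3R)-5-methoxy-3-[4-methoxy-5-(3-methylbut-2-enyl)-6-oxocyclohexa-1,4-dien-1-yl]-7-(methoxymethoxy)chroman-8-carboxylate (keto tautomer of 21) | COC1=C(CC=C(C)C)C(=O)C(=CC1)[C@@H]4COc2c(C(=O)OC)c(OCOC)cc(OC)c2C4 | intermediate
21 | methyl (3R)-3-[2-hydroxy-4-methoxy-3-(3-methylbut-2-enyl)phenyl]-5-methoxy-7-(methoxymethoxy)chroman-8-carboxylate | COc1ccc([C@@H]2COc3c(C(=O)OC)c(OCOC)cc(OC)c3C2)c(O)c1CC=C(C)C | intermediate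
22 | [(3R)-3-[2-hydroxy-4-methoxy-3-(3-methylbut-2-enyl)phenyl]-5-methoxy-7-(methoxymethoxy)chroman-8-yl]methanol | COc1ccc([C@@H]2COc3c(CO)c(OCOC)cc(OC)c3C2)c(O)c1CC=C(C)C | intermediate
23 | (3R)-3-[2-hydroxy-4-methoxy-3-(3-methylbut-2-enyl)phenyl]-5-methoxy-7-(methoxymethoxy)chroman-8-carbaldehyde | COc1ccc([C@@H]2COc3c(C=O)c(OCOC)cc(OC)c3C2)c(O)c1CC=C(C)C | intermediate
24 | (3R)-7-hydroxy-3-[2-hydroxy-4-methoxy-3-(3-methylbut-2-enyl)phenyl]-5-methoxychroman-8-carbaldehyde | COc1ccc([C@@H]2COc3c(C=O)c(O)cc(OC)c3C2)c(O)c1CC=C(C)C | target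

Total step count: 13.
Longest linear sequence: 11 steps (steps 1–5 and 8–13); steps 6 and 7 form the side branch to enone 12.

Steps most likely to fail

Step 8. The conjugate addition may be overtaken by attack at the ketone carbonyl or by oligomerisation of the vinyl ketone, the activated enone may cyclise onto its own prenyl alkene, or the enolates may not equilibrate before the Claisen closure. The fallback exchanges the roles of donor and acceptor and needs no vinyl ketone. It sets out from compound 8: its lithium enolate (LiN(i-Pr)2, THF, −78 °C) is treated with (CH2=NMe2)I to give the β-dimethylamino ester F1, MeI converts this into the methiodide F2, and aqueous NaHCO3 eliminates trimethylamine to give the 2-substituted acrylate F3. The kinetic lithium enolate of ketone 9 (LiN(i-Pr)2, THF, −78 °C, methyl side) is then added to F3 in a Michael reaction that forms C5'–C6' and gives keto ester 15, which KOt-Bu in THF/t-BuOH closes as in step 8. The fallback comes back to the route at compound 16. F3 must be consumed at low temperature, because deprotonation at its γ-position (C3) would racemise the stereocentre.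

Step 10. Deprotonation of the hindered tertiary C1'–H may be incomplete or give way to γ-deprotonation at C5', C–Se bond formation at the tetrasubstituted enolate may be slow, the selenoxide may eliminate toward C3–H instead of C6'–H and so erode the C3 configuration, and selenenic acid may add to the prenyl alkene. The fallback aromatises before the two oxygens are differentiated and sets out from dione 16, so that step 9 is bypassed as well. The dianion (LiN(i-Pr)2, 2.2 equiv, THF, −78 °C) is selenenylated with PhSeBr at the unhindered C5' to give the C5' selenide F4; H2O2/pyridine oxidises it to the selenoxide F5, which can eliminate only toward C6' and gives the cyclohexenedione F6, whose enolisation affords the resorcinol F7. Methylation with MeI (1.0 equiv) and K2CO3 in acetone should take the 4'-OH, since the 2'-OH lies between two ortho substituents. The fallback comes back to the route at compound 21.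

Step 3. Facial selectivity in the attack of the enamine on an unsubstituted quinone methide may be low, the product may racemise through its open hydroxy aldehyde form under the basic amine conditions, or the quinone methide may trap the catalyst by N-alkylation. The fallback sets the stereocentre by hydrogenation instead and sets out from compound 6 as obtained, whatever its enantiomeric purity (an achiral amine such as pyrrolidine could then serve in step 3). Dehydration with PPTS (cat.) in toluene at 80 °C gives the 4H-chromene F8, and asymmetric hydrogenation of this cyclic enol ether with [Ir(cod)(L)]BArF (L = a chiral phosphinooxazoline, enantiomer chosen to give R; H2 50 bar, CH2Cl2) should give the (3R)-chroman. The fallback comes back to the route at compound 7.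

Further compounds
F1 | step 8 | methyl (3R)-3-[3-(dimethylamino)-1-methoxy-1-oxopropan-2-yl]-5-methoxy-7-(methoxymethoxy)chroman-8-carboxylate | COC(=O)C(CN(C)C)[C@@H]1COc2c(C(=O)OC)c(OCOC)cc(OC)c2C1
F2 | step 8 | [2-[(3R)-8-(methoxycarbonyl)-5-methoxy-7-(methoxymethoxy)chroman-3-yl]-3-methoxy-3-oxopropyl]trimethylammonium iodide | COC(=O)C(C[N+](C)(C)C)[C@@H]1COc2c(C(=O)OC)c(OCOC)cc(OC)c2C1.[I-]
F3 | step 8 | methyl (3R)-5-methoxy-3-(3-methoxy-3-oxoprop-1-en-2-yl)-7-(methoxymethoxy)chroman-8-carboxylate | COC(=O)C(=C)[C@@H]1COc2c(C(=O)OC)c(OCOC)cc(OC)c2C1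
F4 | step 10 | methyl (3R)-3-[2,4-dioxo-3-(3-methylbut-2-enyl)-5-(phenylselanyl)cyclohexyl]-5-methoxy-7-(methoxymethoxy)chroman-8-carboxylate | CC(C)=CCC1C(=O)C([Se]c3ccccc3)CC(C1=O)[C@@H]4COc2c(C(=O)OC)c(OCOC)cc(OC)c2C4
F5 | step 10 | methyl (3R)-3-[2,4-dioxo-3-(3-methylbut-2-enyl)-5-(phenylseleninyl)cyclohexyl]-5-methoxy-7-(methoxymethoxy)chroman-8-carboxylate | CC(C)=CCC1C(=O)C([Se](=O)c3ccccc3)CC(C1=O)[C@@H]4COc2c(C(=O)OC)c(OCOC)cc(OC)c2C4
F6 | step 10 | methyl (3R)-3-[2,4-dioxo-3-(3-methylbut-2-enyl)cyclohex-5-en-1-yl]-5-methoxy-7-(methoxymethoxy)chroman-8-carboxylate | CC(C)=CCC1C(=O)C=CC(C1=O)[C@@H]4COc2c(C(=O)OC)c(OCOC)cc(OC)c2C4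
F7 | step 10 | methyl (3R)-3-[2,4-dihydroxy-3-(3-methylbut-2-enyl)phenyl]-5-methoxy-7-(methoxymethoxy)chroman-8-carboxylate | CC(C)=CCc1c(O)ccc([C@@H]2COc3c(C(=O)OC)c(OCOC)cc(OC)c3C2)c1O
F8 | step 3 | methyl 7-hydroxy-5-methoxy-3-(2-methoxy-2-oxoethyl)-4H-chromene-8-carboxylate | COC(=O)CC1=COc2c(C(=O)OC)c(O)cc(OC)c2C1
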